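**Retrosynthetic overview**
1. The target (halocynthiaxanthin) is cut at C12–C13 into a C16 epoxy half, a C23 acetylenic half and the C20 methyl group. One flask: hydrozirconation of the terminal alkyne C11≡C12 of 19, trans-selective Negishi alkenylation of the C13 gem-dibromide 29, then methylation of the remaining C13–Br bond.
2. Enabling feature: C13 is a fully substituted sp2 carbon that carries only C12, C14 and the one-carbon branch C20, so it can be a CBr2 terminus whose two C–Br bonds differ (cis or trans to the C14–C15 polyene arm). C12 is an unsubstituted CH at the end of the C9=C10–C11=C12 diene, so it can be the CH of a terminal alkyne. The C8 ketone is carried as a silyl-protected allylic alcohol.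
3. 19: actinol → enol triflate → carbonylation → Sharpless epoxidation (oxirane C5–O–C6) → C7–C8 homologation → C8–C9 bond by alkenylzinc addition → C11≡C12 by Colvin rearrangement.
4. 29: same triflate → Sonogashira (C6'–C7') → Horner–Wadsworth–Emmons (C11'=C12') → Wittig (C15'=C15) → dibromo-olefination (C13=C14).
5. Rings: both six-membered rings (ring A, C1–C6; ring B, C1'–C6') come intact from actinol. The oxirane is the only ring made (step 5, before the key step). The key step closes no ring. End game: desilylation, then MnO2 oxidation of C8–OH.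

Key step: step 20

Remark: the C8 carbinol centre made in step 10 is carried as a mixture of both epimers (left undefined in the SMILES of 16–19 and 30–33) because step 22 oxidises it to the ketone; compounds 1, 13, 20 and 23 are taken to be commercial.

Abbreviations: TBS = tert-butyldimethylsilyl. RB = (4R)-4-(TBSO)-2,6,6-trimethylcyclohex-1-en-1-yl. RA = (1S,4S,6R)-4-(TBSO)-2,2,6-trimethyl-7-oxabicyclo[4.1.0]heptan-1-yl, oxirane anti to the silyloxy group. Carotenoid numbering is used for positions.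

Step 1
Reactants: 1 (4R,6R)-4-hydroxy-2,2,6-trimethylcyclohexan-1-one (actinol)
Product: 2 (4R,6R)-4-(TBSO)-2,2,6-trimethylcyclohexan-1-one
Conditions: TBSCl, imidazole, DMF, rt
Reagents that add atoms: tert-butyldimethylsilyl chloride, CC(C)(C)[Si](C)(C)Cl
Why: silyl ether formation on an unhindered secondary alcohol is routine, and both stereocentres come from 1 and are not touched.

Step 2
Reactants: 2 (4R,6R)-4-(TBSO)-2,2,6-trimethylcyclohexan-1-one
Product: 4 (4R)-4-(TBSO)-2,6,6-trimethylcyclohex-1-en-1-yl trifluoromethanesulfonate, via lithium enolate 3 (not isolated)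
Conditions: LiN(iPr)2, THF, −78 to 0 °C; then PhNTf2, −78 °C to rt
Reagents that add atoms: N-phenylbis(trifluoromethanesulfonimide), O=S(=O)(N(c1ccccc1)S(=O)(=O)C(F)(F)F)C(F)(F)F
Why: the ketone can enolise only toward the methyl-bearing carbon because the other α-carbon is quaternary, so O-triflation of the single enolate should give the tetrasubstituted enol triflate (enol triflate formation); the methyl-bearing stereocentre is erased on purpose and the silyloxy centre stays.

Step 3
Reactants: 4 (4R)-4-(TBSO)-2,6,6-trimethylcyclohex-1-en-1-yl trifluoromethanesulfonate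
Product: 5 methyl (4R)-4-(TBSO)-2,6,6-trimethylcyclohex-1-ene-1-carboxylate
Conditions: Pd(OAc)2 (cat.), PPh3, CO (1 atm), MeOH, Et3N, DMF, rt to 50 °C
Reagents that add atoms: carbon monoxide, [C-]#[O+]; methanol, CO
Why: zerovalent palladium inserts into the vinyl C–OTf bond, CO inserts and methanol cleaves the acylpalladium to the conjugated ester (palladium-catalysed alkoxycarbonylation of an enol triflate).

Step 4
Reactants: 5 methyl (4R)-4-(TBSO)-2,6,6-trimethylcyclohex-1-ene-1-carboxylate
Product: 6 [(4R)-4-(TBSO)-2,6,6-trimethylcyclohex-1-en-1-yl]methanol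
Conditions: i-Bu2AlH, CH2Cl2, −78 °C; aq. KNaC4H4O6
Reagents that add atoms: none
Why: two hydride transfers reduce the conjugated ester in 1,2-fashion to the primary allylic alcohol that the epoxidation needs (i-Bu2AlH ester reduction).

Step 5
Reactants: 6 [(4R)-4-(TBSO)-2,6,6-trimethylcyclohex-1-en-1-yl]methanol
Product: 7 [(1R,4S,6R)-4-(TBSO)-2,2,6-trimethyl-7-oxabicyclo[4.1.0]heptan-1-yl]methanol
Conditions: Ti(OiPr)4 (cat.), D-(−)-diethyl tartrate (cat.), t-BuOOH, 4 Å MS, CH2Cl2, −20 °C
Reagents that add atoms: tert-butyl hydroperoxide, CC(C)(C)OO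
Why: in the Sharpless asymmetric epoxidation the titanium tartrate complex bound to the primary allylic alcohol delivers oxygen to the face fixed by D-(−)-diethyl tartrate, which is the face anti to the silyloxy group, so both oxirane carbons (C5 and C6) are set by the reagent.

Step 6
Reactants: 7 [(1R,4S,6R)-4-(TBSO)-2,2,6-trimethyl-7-oxabicyclo[4.1.0]heptan-1-yl]methanol
Product: 8 (1S,4S,6R)-4-(TBSO)-2,2,6-trimethyl-7-oxabicyclo[4.1.0]heptane-1-carbaldehyde
Conditions: Pr4N[RuO4] (cat.), N-methylmorpholine N-oxide, 4 Å MS, CH2Cl2, 0 °C to rt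
Reagents that add atoms: none
Why: the neutral perruthenate/N-oxide oxidation of a primary alcohol stops at the aldehyde and spares oxirane and silyl ether, and the α-carbon is quaternary and cannot epimerise.

Step 7
Reactants: 8 (1S,4S,6R)-4-(TBSO)-2,2,6-trimethyl-7-oxabicyclo[4.1.0]heptane-1-carbaldehyde
Product: 9 (1S,4S,6R)-1-ethenyl-4-(TBSO)-2,2,6-trimethyl-7-oxabicyclo[4.1.0]heptane
Conditions: MePPh3Br, KOtBu, THF, 0 °C; then 8, 0 °C to rt
Reagents that add atoms: methyltriphenylphosphonium bromide, C[P+](c1ccccc1)(c1ccccc1)c1ccccc1.[Br-]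
Why: Wittig methylenation of a non-enolisable aldehyde by the unstabilised ylide is fast at low temperature and does not touch the oxirane.

Step 8
Reactants: 9 (1S,4S,6R)-1-ethenyl-4-(TBSO)-2,2,6-trimethyl-7-oxabicyclo[4.1.0]heptane
Product: 11 2-[RA]ethan-1-ol, via B-alkyl-9-BBN 10 (not isolated)
Conditions: 9-BBN-H, THF, 0 °C to rt; then NaOH, H2O2, 0 °C
Reagents that add atoms: hydrogen peroxide, OO
Why: the bulky dialkylborane adds anti-Markovnikov to the monosubstituted alkene, boron going to the terminal carbon (the future C8), and alkaline peroxide oxidation gives the primary alcohol (hydroboration–oxidation).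

Step 9
Reactants: 11 2-[RA]ethan-1-ol
Product: 12 2-[RA]acetaldehyde
Conditions: Pr4N[RuO4] (cat.), N-methylmorpholine N-oxide, 4 Å MS, CH2Cl2, 0 °C; used at once
Reagents that add atoms: none
Why: the same neutral perruthenate oxidation should give the β,γ-epoxy aldehyde without the base that would open the oxirane by β-elimination.

Step 10
Reactants: 12 2-[RA]acetaldehyde; 13 1,1-diethoxybut-2-yne
Product: 16 (3E)-5,5-diethoxy-3-methyl-1-[RA]pent-3-en-2-ol (both C2 epimers), via alkenylzirconocene chloride 14 (not isolated), via alkenyl(methyl)zinc 15 (not isolated)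
Conditions: 13, Cp2Zr(H)Cl, CH2Cl2, rt; Me2Zn, toluene, −65 °C; then 12, 0 °C; aq. NaHCO3
Reagents that add atoms: none
Why: syn-hydrozirconation of the internal alkyne puts zirconium on the methyl-bearing carbon, away from the bulky acetal, and transmetalation to zinc followed by non-basic 1,2-addition to the aldehyde forms the C8–C9 bond with the 9E geometry fixed by the syn addition (hydrozirconation, zinc transmetalation, carbonyl addition), while the new C8 carbinol centre is not controlled and need not be.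

Step 11
Reactants: 16 (3E)-5,5-diethoxy-3-methyl-1-[RA]pent-3-en-2-ol
Product: 17 (3E)-2-(TBSO)-5,5-diethoxy-3-methyl-1-[RA]pent-3-ene
Conditions: TBSCl, imidazole, DMF, rt
Reagents that add atoms: tert-butyldimethylsilyl chloride, CC(C)(C)[Si](C)(C)Cl
Why: silylation of the secondary allylic alcohol under basic conditions without a Lewis acid keeps the acetal and masks C8–OH for the organometallic steps (silyl ether formation).

Step 12
Reactants: 17 (3E)-2-(TBSO)-5,5-diethoxy-3-methyl-1-[RA]pent-3-ene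
Product: 18 (2E)-4-(TBSO)-3-methyl-5-[RA]pent-2-enal
Conditions: oxalic acid (cat.), wet SiO2, CH2Cl2, rt
Reagents that add atoms: water, O
Why: an α,β-unsaturated acetal hydrolyses through a stabilised allylic oxocarbenium ion under acid so mild that oxirane and silyl ethers should survive (acetal hydrolysis).

Step 13
Reactants: 18 (2E)-4-(TBSO)-3-methyl-5-[RA]pent-2-enal
Product: 19 (3E)-2-(TBSO)-3-methyl-1-[RA]hex-3-en-5-yne
Conditions: Me3SiCHN2, n-BuLi, THF, −78 °C; then 18, −78 °C to rt
Reagents that add atoms: (trimethylsilyl)diazomethane, C[Si](C)(C)C=[N+]=[N-]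
Why: lithiated trimethylsilyldiazomethane adds to the aldehyde, lithium trimethylsilanolate is lost in a Peterson-type step and the alkylidene carbene rearranges by 1,2-hydrogen shift to the terminal alkyne C11≡C12 (Colvin rearrangement), the aprotic medium avoiding conjugate addition to the enal.

Step 14
Reactants: 4 (4R)-4-(TBSO)-2,6,6-trimethylcyclohex-1-en-1-yl trifluoromethanesulfonate; 20 (2E)-3-methylpent-2-en-4-yn-1-ol
Product: 21 (2E)-3-methyl-5-[RB]pent-2-en-4-yn-1-ol
Conditions: Pd(PPh3)4 (cat.), CuI (cat.), i-Pr2NH, DMF, rt to 40 °C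
Reagents that add atoms: none
Why: Sonogashira coupling of the enol triflate with the terminal alkyne forms the C6'–C7' bond and the ring dienyne in one step and keeps the E geometry of the commercial enynol.

Step 15
Reactants: 21 (2E)-3-methyl-5-[RB]pent-2-en-4-yn-1-ol
Product: 22 (2E)-3-methyl-5-[RB]pent-2-en-4-ynal
Conditions: MnO2, CH2Cl2, rt
Reagents that add atoms: none
Why: MnO2 oxidises only the allylic primary alcohol, giving the conjugated aldehyde (allylic oxidation).

Step 16
Reactants: 22 (2E)-3-methyl-5-[RB]pent-2-en-4-ynal; 23 diethyl (3-cyano-2-methylprop-2-en-1-yl)phosphonate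
Product: 25 (2E,4E,6E)-3,7-dimethyl-9-[RB]nona-2,4,6-trien-8-ynenitrile, via lithiated phosphonate 24 (not isolated)
Conditions: 23, LiN(SiMe3)2, THF/DMPU, −78 °C; then 22, −78 to 0 °C
Reagents that add atoms: none
Why: Horner–Wadsworth–Emmons olefination with the lithiated allylic phosphonate forms C11'=C12' with E selectivity, and the 13'E nitrile, the thermodynamically preferred isomer, is freed from any 13'Z isomer by chromatography.

Step 17
Reactants: 25 (2E,4E,6E)-3,7-dimethyl-9-[RB]nona-2,4,6-trien-8-ynenitrile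
Product: 27 (2E,4E,6E)-3,7-dimethyl-9-[RB]nona-2,4,6-trien-8-ynal, via N-aluminoimine 26 (not isolated)
Conditions: i-Bu2AlH, CH2Cl2, −78 °C; then wet SiO2, 0 °C
Reagents that add atoms: water, O
Why: one hydride adds to the nitrile to give an N-aluminoimine that resists further reduction and hydrolyses on work-up to the aldehyde (i-Bu2AlH nitrile reduction).

Step 18
Reactants: 27 (2E,4E,6E)-3,7-dimethyl-9-[RB]nona-2,4,6-trien-8-ynal
Product: 28 (2E,4E,6E,8E)-5,9-dimethyl-11-[RB]undeca-2,4,6,8-tetraen-10-ynal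
Conditions: Ph3P=CHCHO, toluene, 70 °C, dark
Reagents that add atoms: (triphenylphosphoranylidene)acetaldehyde, O=CC=P(c1ccccc1)(c1ccccc1)c1ccccc1
Why: Wittig reaction with the stabilised formylmethylene ylide adds C15 and C14 as an E enal, and the more conjugated product aldehyde is less electrophilic than 27, which limits a second homologation.

Step 19
Reactants: 28 (2E,4E,6E,8E)-5,9-dimethyl-11-[RB]undeca-2,4,6,8-tetraen-10-ynal
Product: 29 (3E,5E,7E,9E)-1,1-dibromo-6,10-dimethyl-12-[RB]dodeca-1,3,5,7,9-pentaen-11-yne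
Conditions: CBr4, PPh3, Zn, CH2Cl2, rt; then 28, 0 °C, dark
Reagents that add atoms: carbon tetrabromide, BrC(Br)(Br)Br
Why: Wittig-type dibromo-olefination by the ylide made from CBr4, PPh3 and zinc (first stage of the Corey–Fuchs sequence) turns the aldehyde into the C13 gem-dibromide under neutral conditions.

Step 20
Reactants: 19 (3E)-2-(TBSO)-3-methyl-1-[RA]hex-3-en-5-yne; 29 (3E,5E,7E,9E)-1,1-dibromo-6,10-dimethyl-12-[RB]dodeca-1,3,5,7,9-pentaen-11-yne
Product: 32 (3S,5R,6S,3'R,8RS)-3,8,3'-tris(TBSO)-5,6-epoxy-7',8'-didehydro-5,6,7,8-tetrahydro-β,β-carotene, via dienylzirconocene chloride 30 (not isolated), via 13-bromo coupling product 31 (not isolated)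
Conditions: 19, Cp2Zr(H)Cl, THF, rt, dark; then 29, PdCl2(DPEphos) (cat.), ZnBr2 (cat.), 0 °C to rt; then Me2Zn, Pd(t-Bu3P)2 (cat.), rt
Reagents that add atoms: dimethylzinc, C[Zn]C
Why: syn-addition of Cp2Zr(H)Cl to the terminal alkyne of 19 puts zirconium on C12 and fixes the 11E double bond; zerovalent palladium then inserts only into the C13–Br bond of 29 that is trans to the polyene arm, the C12 dienyl group is passed from zirconium to palladium (ZnBr2 as shuttle) and reductive elimination forms the C12–C13 bond, after which the remaining, more hindered C13–Br bond is replaced by methyl from Me2Zn under Pd(t-Bu3P)2 with retention, so that C20 ends up cis to C15 and the 13E geometry results. The closest known reaction type is the one-pot Negishi sequence of trans-selective monoalkenylation of a 1,1-dibromo-1-alkene by an alkenylzirconocene followed by methylation of the resulting 2-bromo-1,3-diene with a methylzinc reagent. No ring is closed and no stereocentre is created; the stereochemical output is the geometry of the two double bonds that flank the new bond, set by the syn hydrometalation for C11=C12 and by the order in which the two bromine atoms react for C13=C14. The step needs chemoselective hydrozirconation (secured by adding 29 with its internal alkyne only after the hydride is consumed, and by the terminal alkyne reacting far faster than oxirane or silyl ethers), site selectivity between the two bromines (secured by the steric difference between the bromine cis and the bromine trans to the C15 arm) and retention in the methylation (secured by the bulky, electron-rich t-Bu3P ligand, which makes reductive elimination faster than π–σ–π isomerisation of the dienylpalladium species).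

Step 21
Reactants: 32 (3S,5R,6S,3'R,8RS)-3,8,3'-tris(TBSO)-5,6-epoxy-7',8'-didehydro-5,6,7,8-tetrahydro-β,β-carotene
Product: 33 (3S,5R,6S,3'R,8RS)-5,6-epoxy-7',8'-didehydro-5,6,7,8-tetrahydro-β,β-carotene-3,8,3'-triol
Conditions: Bu4NF, AcOH, THF, rt, dark
Reagents that add atoms: none
Why: fluoride cleaves all three silyl ethers while acetic acid buffers the alkoxides, so oxirane and polyene are not exposed to strong base (fluoride desilylation).

Step 22
Reactants: 33 (3S,5R,6S,3'R,8RS)-5,6-epoxy-7',8'-didehydro-5,6,7,8-tetrahydro-β,β-carotene-3,8,3'-triol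
Product: 34 (3S,5R,6S,3'R)-5,6-epoxy-3,3'-dihydroxy-7',8'-didehydro-5,6,7,8-tetrahydro-β,β-caroten-8-one (halocynthiaxanthin, CNP0332618.1)
Conditions: MnO2, CH2Cl2, rt, dark
Reagents that add atoms: none
Why: MnO2 oxidises only the C8 alcohol, which is allylic and conjugated to the polyene, and leaves the two saturated secondary alcohols alone, so both C8 epimers converge on the target under neutral conditions that spare the β,γ-epoxy ketone (allylic oxidation).

**Compound list**
1 | (4R,6R)-4-hydroxy-2,2,6-trimethylcyclohexan-1-one (actinol) | CC1(C)C[C@H](O)C[C@@H](C)C1=O | starting material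
2 | (4R,6R)-4-(TBSO)-2,2,6-trimethylcyclohexan-1-one | CC1(C)C[C@H](O[Si](C)(C)C(C)(C)C)C[C@@H](C)C1=O | intermediate
3 | lithium (4R)-4-(TBSO)-2,6,6-trimethylcyclohex-1-en-1-olate | [Li+].CC1=C([O-])C(C)(C)C[C@H](O[Si](C)(C)C(C)(C)C)C1 | intermediate (not isolated)
4 | (4R)-4-(TBSO)-2,6,6-trimethylcyclohex-1-en-1-yl trifluoromethanesulfonate | CC1=C(OS(=O)(=O)C(F)(F)F)C(C)(C)C[C@H](O[Si](C)(C)C(C)(C)C)C1 | intermediate
5 | methyl (4R)-4-(TBSO)-2,6,6-trimethylcyclohex-1-ene-1-carboxylate | CC1=C(C(=O)OC)C(C)(C)C[C@H](O[Si](C)(C)C(C)(C)C)C1 | intermediate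
6 | [(4R)-4-(TBSO)-2,6,6-trimethylcyclohex-1-en-1-yl]methanol | CC1=C(CO)C(C)(C)C[C@H](O[Si](C)(C)C(C)(C)C)C1 | intermediate
7 | [(1R,4S,6R)-4-(TBSO)-2,2,6-trimethyl-7-oxabicyclo[4.1.0]heptan-1-yl]methanol | OC[C@@]12O[C@]1(C)C[C@@H](O[Si](C)(C)C(C)(C)C)CC2(C)C | intermediate
8 | (1S,4S,6R)-4-(TBSO)-2,2,6-trimethyl-7-oxabicyclo[4.1.0]heptane-1-carbaldehyde | O=C[C@@]12O[C@]1(C)C[C@@H](O[Si](C)(C)C(C)(C)C)CC2(C)C | intermediate
9 | (1S,4S,6R)-1-ethenyl-4-(TBSO)-2,2,6-trimethyl-7-oxabicyclo[4.1.0]heptane | C=C[C@@]12O[C@]1(C)C[C@@H](O[Si](C)(C)C(C)(C)C)CC2(C)C | intermediate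
10 | 9-{2-[RA]ethyl}-9-borabicyclo[3.3.1]nonane | B1(C2CCCC1CCC2)CC[C@@]12O[C@]1(C)C[C@@H](O[Si](C)(C)C(C)(C)C)CC2(C)C | intermediate (not isolated)
11 | 2-[RA]ethan-1-ol | OCC[C@@]12O[C@]1(C)C[C@@H](O[Si](C)(C)C(C)(C)C)CC2(C)C | intermediate
12 | 2-[RA]acetaldehyde | O=CC[C@@]12O[C@]1(C)C[C@@H](O[Si](C)(C)C(C)(C)C)CC2(C)C | intermediate
13 | 1,1-diethoxybut-2-yne | CC#CC(OCC)OCC | starting material
14 | chloro[(2E)-4,4-diethoxybut-2-en-2-yl]zirconocene | CCOC(OCC)/C=C(\C)[Zr](Cl)(C1C=CC=C1)C1C=CC=C1 | intermediate (not isolated)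
15 | [(2E)-4,4-diethoxybut-2-en-2-yl](methyl)zinc | CCOC(OCC)/C=C(\C)[Zn]C | intermediate (not isolated)
16 | (3E)-5,5-diethoxy-3-methyl-1-[RA]pent-3-en-2-ol, both C2 epimers | CCOC(OCC)/C=C(\C)C(O)C[C@@]12O[C@]1(C)C[C@@H](O[Si](C)(C)C(C)(C)C)CC2(C)C | intermediate
17 | (3E)-2-(TBSO)-5,5-diethoxy-3-methyl-1-[RA]pent-3-ene | CCOC(OCC)/C=C(\C)C(O[Si](C)(C)C(C)(C)C)C[C@@]12O[C@]1(C)C[C@@H](O[Si](C)(C)C(C)(C)C)CC2(C)C | intermediate
18 | (2E)-4-(TBSO)-3-methyl-5-[RA]pent-2-enal | O=C/C=C(\C)C(O[Si](C)(C)C(C)(C)C)C[C@@]12O[C@]1(C)C[C@@H](O[Si](C)(C)C(C)(C)C)CC2(C)C | intermediate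
19 | (3E)-2-(TBSO)-3-methyl-1-[RA]hex-3-en-5-yne | C#C/C=C(\C)C(O[Si](C)(C)C(C)(C)C)C[C@@]12O[C@]1(C)C[C@@H](O[Si](C)(C)C(C)(C)C)CC2(C)C | intermediate
20 | (2E)-3-methylpent-2-en-4-yn-1-ol | C#C/C(C)=C/CO | starting material
21 | (2E)-3-methyl-5-[RB]pent-2-en-4-yn-1-ol | CC1=C(C#C/C(C)=C/CO)C(C)(C)C[C@H](O[Si](C)(C)C(C)(C)C)C1 | intermediate
22 | (2E)-3-methyl-5-[RB]pent-2-en-4-ynal | CC1=C(C#C/C(C)=C/C=O)C(C)(C)C[C@H](O[Si](C)(C)C(C)(C)C)C1 | intermediate
23 | diethyl (3-cyano-2-methylprop-2-en-1-yl)phosphonate (E/Z mixture as sold) | CCOP(=O)(CC(C)=CC#N)OCC | starting material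
24 | lithium salt of 23 (allylic carbanion) | [Li+].CCOP(=O)([CH-]C(C)=CC#N)OCC | intermediate (not isolated)
25 | (2E,4E,6E)-3,7-dimethyl-9-[RB]nona-2,4,6-trien-8-ynenitrile | CC1=C(C#C/C(C)=C/C=C/C(C)=C/C#N)C(C)(C)C[C@H](O[Si](C)(C)C(C)(C)C)C1 | intermediate
26 | N-(diisobutylalumanyl)imine of 27 | CC1=C(C#C/C(C)=C/C=C/C(C)=C/C=N[Al](CC(C)C)CC(C)C)C(C)(C)C[C@H](O[Si](C)(C)C(C)(C)C)C1 | intermediate (not isolated)
27 | (2E,4E,6E)-3,7-dimethyl-9-[RB]nona-2,4,6-trien-8-ynal | CC1=C(C#C/C(C)=C/C=C/C(C)=C/C=O)C(C)(C)C[C@H](O[Si](C)(C)C(C)(C)C)C1 | intermediate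
28 | (2E,4E,6E,8E)-5,9-dimethyl-11-[RB]undeca-2,4,6,8-tetraen-10-ynal | CC1=C(C#C/C(C)=C/C=C/C(C)=C/C=C/C=O)C(C)(C)C[C@H](O[Si](C)(C)C(C)(C)C)C1 | intermediate
29 | (3E,5E,7E,9E)-1,1-dibromo-6,10-dimethyl-12-[RB]dodeca-1,3,5,7,9-pentaen-11-yne | CC1=C(C#C/C(C)=C/C=C/C(C)=C/C=C/C=C(Br)Br)C(C)(C)C[C@H](O[Si](C)(C)C(C)(C)C)C1 | intermediate
30 | chloro[(1E,3E)-5-(TBSO)-4-methyl-6-RA-hexa-1,3-dien-1-yl]zirconocene | Cl[Zr](C1C=CC=C1)(C1C=CC=C1)/C=C/C=C(\C)C(O[Si](C)(C)C(C)(C)C)C[C@@]12O[C@]1(C)C[C@@H](O[Si](C)(C)C(C)(C)C)CC2(C)C | intermediate (not isolated)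
31 | (13Z)-13-bromo-20-nor analogue of 32 (bromine cis to C15, C12 trans to C15) | CC1=C(C#C/C(C)=C/C=C/C(C)=C/C=C/C=C(Br)/C=C/C=C(\C)C(O[Si](C)(C)C(C)(C)C)C[C@@]23O[C@]2(C)C[C@@H](O[Si](C)(C)C(C)(C)C)CC3(C)C)C(C)(C)C[C@H](O[Si](C)(C)C(C)(C)C)C1 | intermediate (not isolated)
32 | (3S,5R,6S,3'R,8RS)-3,8,3'-tris(TBSO)-5,6-epoxy-7',8'-didehydro-5,6,7,8-tetrahydro-β,β-carotene | CC1=C(C#C/C(C)=C/C=C/C(C)=C/C=C/C=C(C)/C=C/C=C(\C)C(O[Si](C)(C)C(C)(C)C)C[C@@]23O[C@]2(C)C[C@@H](O[Si](C)(C)C(C)(C)C)CC3(C)C)C(C)(C)C[C@H](O[Si](C)(C)C(C)(C)C)C1 | intermediate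
33 | (3S,5R,6S,3'R,8RS)-5,6-epoxy-7',8'-didehydro-5,6,7,8-tetrahydro-β,β-carotene-3,8,3'-triol | CC1=C(C#C/C(C)=C/C=C/C(C)=C/C=C/C=C(C)/C=C/C=C(\C)C(O)C[C@@]23O[C@]2(C)C[C@@H](O)CC3(C)C)C(C)(C)C[C@H](O)C1 | intermediate
34 | (3S,5R,6S,3'R)-5,6-epoxy-3,3'-dihydroxy-7',8'-didehydro-5,6,7,8-tetrahydro-β,β-caroten-8-one (halocynthiaxanthin, CNP0332618.1) | CC1=C(C#C/C(C)=C/C=C/C(C)=C/C=C/C=C(C)/C=C/C=C(\C)C(=O)C[C@@]23O[C@]2(C)C[C@@H](O)CC3(C)C)C(C)(C)C[C@H](O)C1 | target

Total step count: 22. Longest linear sequence: 16 steps (steps 1–13, then 20–22).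

**Steps most likely to fail**

Step 20 (key step). What may go wrong: loss of the C13 geometry by π–σ–π isomerisation of the bromodienylpalladium species during the methylation stage, or incomplete discrimination between the two C–Br bonds in the first oxidative addition; either would lead to 13Z material. Fallback: the methyl group is installed before the union. Setting out from 29, treatment with n-BuLi (2 equiv, THF, −78 °C) and then MeI would give the methyl-capped diyne (4R)-4-(TBSO)-1-[(3E,5E,7E,9E)-3,7-dimethyltrideca-3,5,7,9-tetraene-1,11-diyn-1-yl]-2,6,6-trimethylcyclohex-1-ene F1. Hydrozirconation of its unhindered methyl-substituted alkyne (Cp2Zr(H)Cl, THF, 40 °C) and iodinolysis would give the vinyl iodide (4R)-4-(TBSO)-1-[(3E,5E,7E,9E,11E)-12-iodo-3,7-dimethyltrideca-3,5,7,9,11-pentaen-1-yn-1-yl]-2,6,6-trimethylcyclohex-1-ene F2, whose geometry can be checked before the coupling. A Negishi coupling of F2 with the dienylzirconocene chloride 30 made from 19 (Pd(PPh3)4 cat., ZnCl2 cat., THF, rt) comes back to the route at 32.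

Step 10. What may go wrong: hydrozirconation with the wrong regiochemistry (zirconium on the acetal-bearing carbon), and opening of the oxirane of 12 by β-elimination while the slow addition of a hindered alkenylzinc is awaited. Fallback: setting out from 13, hydrozirconation followed by iodinolysis would give the vinyl iodide (2E)-4,4-diethoxy-2-iodobut-2-ene F3, which can be freed from its regioisomer by chromatography. A Nozaki–Hiyama–Kishi coupling of F3 with 12 (CrCl2, NiCl2 cat., DMSO, rt) is non-basic and comes back to the route at 16.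

Step 8. What may go wrong: transfer of hydride to the allylic oxirane (reductive SN2′ opening to an allylic alcohol) in competition with hydroboration of the vinyl group. Fallback: the two-carbon arm is built before the oxirane. Setting out from 4, a Stille coupling with tributyl(vinyl)stannane (Pd(PPh3)4 cat., LiCl, THF, reflux) would give the diene (4R)-4-(TBSO)-1-ethenyl-2,6,6-trimethylcyclohex-1-ene F4. Treatment with 9-BBN-H and then NaOH/H2O2 would give the homoallylic alcohol 2-[RB]ethan-1-ol F5. Epoxidation of the tetrasubstituted ring alkene with m-CPBA (NaHCO3, CH2Cl2, 0 °C) and chromatographic separation of the isomer with the oxirane anti to the silyloxy group comes back to the route at 11, at the price of substrate-controlled instead of reagent-controlled facial selectivity.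

**Further compounds**
F1 | step 20 | (4R)-4-(TBSO)-1-[(3E,5E,7E,9E)-3,7-dimethyltrideca-3,5,7,9-tetraene-1,11-diyn-1-yl]-2,6,6-trimethylcyclohex-1-ene | CC1=C(C#C/C(C)=C/C=C/C(C)=C/C=C/C#CC)C(C)(C)C[C@H](O[Si](C)(C)C(C)(C)C)C1
F2 | step 20 | (4R)-4-(TBSO)-1-[(3E,5E,7E,9E,11E)-12-iodo-3,7-dimethyltrideca-3,5,7,9,11-pentaen-1-yn-1-yl]-2,6,6-trimethylcyclohex-1-ene | CC1=C(C#C/C(C)=C/C=C/C(C)=C/C=C/C=C(\C)I)C(C)(C)C[C@H](O[Si](C)(C)C(C)(C)C)C1
F3 | step 10 | (2E)-4,4-diethoxy-2-iodobut-2-ene | CCOC(OCC)/C=C(\C)I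
F4 | step 8 | (4R)-4-(TBSO)-1-ethenyl-2,6,6-trimethylcyclohex-1-ene | CC1=C(C=C)C(C)(C)C[C@H](O[Si](C)(C)C(C)(C)C)C1
F5 | step 8 | 2-[(4R)-4-(TBSO)-2,6,6-trimethylcyclohex-1-en-1-yl]ethan-1-ol | CC1=C(CCO)C(C)(C)C[C@H](O[Si](C)(C)C(C)(C)C)C1
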